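**Plan**

Ring numbering used below: C1 = ring ketone, C2 = ring carbon carrying the propanoic acid arm (stereocentre Cα), C3 = ring carbon carrying the 1,3,3-trimethylcyclohexyl group (quaternary carbon C1'), C6 = ring carbon carrying CH2O.
Enabling feature: the Cα carboxyl on C2 and the CH2O group on C6 flank C1, so acid and formate can be merged retrosynthetically into a seven-membered lactone (Cα, C=O, O, CH2, C6, C1, C2) bridging C2 and C6 of the cyclohexenone ring. The first cut is then the C6–CH2 bond, leading back to a chloromethyl ester tethered over a C6 silyl enol ether.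
The cyclohexenone ring is cut at C2=C3 (aldol condensation) and C4–C5 (Michael addition) into a methyl ketone holding C1' and a vinyl ketone holding Cα. The vinyl ketone is cut at C1–C2 into an alkylzinc reagent and acryloyl chloride.
Forward: the trimethylcyclohexyl methyl ketone is made first (conjugate arylation, geminal dimethylation, arene-to-acid degradation, methyl addition). The cyclohexenone ring is then closed by Michael addition and aldol condensation, the lactone ring follows in the key step, and lactone hydrolysis plus O-formylation finish the synthesis.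
Stereochemistry: C1' (S) from a catalyst-controlled conjugate arylation; Cα (R) carried in unchanged from methyl (S)-3-bromo-2-methylpropanoate; C6 (S) relayed from Cα through the bridged lactone.

Key step: step 11

Remark: the sense of induction in step 1 is taken from the known behaviour of this catalyst with 3-methylcyclohex-2-en-1-one, and the facial preference in step 11 from a hand model of allylic strain; both are expectations.

**Route**

Step 1
Reactants: 1 3-methylcyclohex-2-en-1-one; 2 phenylboronic acid
Product: 3 (3S)-3-methyl-3-phenylcyclohexan-1-one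
Conditions: Pd(OCOCF3)2 (5 mol%), (R)-4-tert-butyl-2-(pyridin-2-yl)-4,5-dihydrooxazole (6 mol%), NH4PF6 (30 mol%), H2O (5 equiv), ClCH2CH2Cl, 40 °C
Reagents that add atoms: none
Why: Palladium-catalysed asymmetric conjugate addition of an arylboronic acid to a β-substituted cyclic enone is established for this pair of partners and should create the quaternary carbon under catalyst control; the (R)-ligand is specified because its enantiomer is known to give the (R)-ketone.

Step 2
Reactants: 3 (3S)-3-methyl-3-phenylcyclohexan-1-one
Product: 4 [(1S)-1,3,3-trimethylcyclohexyl]benzene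
Conditions: Me2Zn (2.2 equiv), TiCl4 (2.2 equiv), CH2Cl2, −30 to 20 °C
Reagents that add atoms: dimethylzinc C[Zn]C (both methyl groups, delivered as dimethyltitanium dichloride C[Ti](C)(Cl)Cl formed with TiCl4)
Why: Geminal dimethylation of a ketone with Me2TiCl2 (methyl addition, ionisation of the tertiary titanium alkoxide, second methyl transfer) should turn C=O into C(CH3)2 on a substrate with no other reactive group, the stereocentre lying two bonds from the reacting carbon.

Step 3
Reactants: 4 [(1S)-1,3,3-trimethylcyclohexyl]benzene
Product: 5 (1S)-1,3,3-trimethylcyclohexane-1-carboxylic acid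
Conditions: RuCl3·xH2O (5 mol%), NaIO4 (15 equiv), MeCN–EtOAc–H2O, 20 °C
Reagents that add atoms: sodium periodate [Na+].[O-]I(=O)(=O)=O (oxygen, relayed by RuO4); water O
Why: Oxidative degradation of a phenyl group to a carboxylic acid by catalytic RuO4 should be clean because the alkyl part has only quaternary and methylene carbons, and no bond of the stereocentre is broken.

Step 4
Reactants: 5 (1S)-1,3,3-trimethylcyclohexane-1-carboxylic acid
Product: 6 1-[(1S)-1,3,3-trimethylcyclohexyl]ethan-1-one
Conditions: MeLi (2.2 equiv), Et2O, 0 to 20 °C; poured into cold 1 M HCl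
Reagents that add atoms: methyllithium [Li]C
Why: Addition of methyllithium to the lithium carboxylate stops at the dilithium gem-diolate, which collapses to the methyl ketone only on acidic quench, the standard ketone synthesis from hindered carboxylic acids.

Step 5
Reactants: 6 1-[(1S)-1,3,3-trimethylcyclohexyl]ethan-1-one
Product: 7 trimethyl({1-[(1S)-1,3,3-trimethylcyclohexyl]ethenyl}oxy)silane
Conditions: LiN(i-Pr)2 (1.1 equiv), THF, −78 °C; Me3SiCl, −78 to 0 °C
Reagents that add atoms: chlorotrimethylsilane C[Si](C)(C)Cl
Why: Kinetic enolisation and O-silylation (silyl enol ether formation) can give only one regioisomer because the methyl group is the only enolisable position.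

Step 6
Reactants: 8 methyl (2S)-3-bromo-2-methylpropanoate; 9 acryloyl chloride
Product: 11 methyl (2R)-2-methyl-4-oxohex-5-enoate, via organozinc bromide 10 (not isolated)
Conditions: Zn dust, LiCl, THF, 45 °C; then 9, Pd(PPh3)4 (5 mol%), THF, 0 to 20 °C
Reagents that add atoms: none
Why: LiCl-assisted zinc insertion into the primary C–Br bond should give a β-ester alkylzinc whose stereocentre is not the metal-bearing carbon and is therefore configurationally safe, and its Negishi-type acylation with the acid chloride forms the C1–C2 bond without conjugate addition (the descriptor changes from S to R only because the priorities change).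

Step 7
Reactants: 7 trimethyl({1-[(1S)-1,3,3-trimethylcyclohexyl]ethenyl}oxy)silane; 11 methyl (2R)-2-methyl-4-oxohex-5-enoate
Product: 13 methyl (2R)-2-methyl-4,8-dioxo-8-[(1S)-1,3,3-trimethylcyclohexyl]octanoate, via silyl enol ether 12 (not isolated)
Conditions: Ph3CSbCl6 (5 mol%), CH2Cl2, −78 °C; then 1 M HCl, THF, 0 °C
Reagents that add atoms: none
Why: Mukaiyama–Michael addition of a silyl enol ether to a vinyl ketone under trityl cation catalysis should form the C4–C5 bond under non-basic conditions that leave Cα untouched, and the acid work-up hydrolyses the transferred silyl enol ether to the 1,5-diketone.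

Step 8
Reactants: 13 methyl (2R)-2-methyl-4,8-dioxo-8-[(1S)-1,3,3-trimethylcyclohexyl]octanoate
Product: 16 (2R)-2-{6-oxo-2-[(1S)-1,3,3-trimethylcyclohexyl]cyclohex-1-en-1-yl}propanoic acid, via diketo acid 14 (not isolated), via ketol acid 15 (not isolated)
Conditions: KOH (6 equiv), MeOH–H2O (3:1), 20 °C then 65 °C; HCl to pH 2
Reagents that add atoms: potassium hydroxide [K+].[OH-]
Why: After saponification, intramolecular aldol condensation (the ring-closing stage of a Robinson annulation) should form C2=C3, since of the three enolisable methylene groups only the one between the chain ketone and Cα can reach the other carbonyl through a six-membered ring, dehydration makes the closure irreversible, and the carboxylate formed first shields Cα–H from epimerisation.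

Step 9
Reactants: 16 (2R)-2-{6-oxo-2-[(1S)-1,3,3-trimethylcyclohexyl]cyclohex-1-en-1-yl}propanoic acid
Product: 17 chloromethyl (2R)-2-{6-oxo-2-[(1S)-1,3,3-trimethylcyclohexyl]cyclohex-1-en-1-yl}propanoate
Conditions: ClCH2OSO2Cl (1.2 equiv), NaHCO3 (4 equiv), Bu4NHSO4 (10 mol%), CH2Cl2–H2O, 0 to 20 °C
Reagents that add atoms: chloromethyl chlorosulfate ClCOS(=O)(=O)Cl
Why: O-Alkylation of the carboxylate with chloromethyl chlorosulfate under phase-transfer conditions is the standard route to chloromethyl esters and should leave the enone and both stereocentres untouched.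

Step 10
Reactants: 17 chloromethyl (2R)-2-{6-oxo-2-[(1S)-1,3,3-trimethylcyclohexyl]cyclohex-1-en-1-yl}propanoate
Product: 18 chloromethyl (2R)-2-{6-[(tert-butyldimethylsilyl)oxy]-2-[(1S)-1,3,3-trimethylcyclohexyl]cyclohexa-1,5-dien-1-yl}propanoate
Conditions: TBSOTf (1.3 equiv), i-Pr2NEt (2.0 equiv), CH2Cl2, −78 to −20 °C
Reagents that add atoms: tert-butyldimethylsilyl triflate CC(C)(C)[Si](C)(C)OS(=O)(=O)C(F)(F)F
Why: Soft enolisation with a silyl triflate and a hindered amine should remove the C6 (α') proton of the O-silylated enone kinetically and give the cross-conjugated 2-silyloxy-1,3-diene (the regiochemistry used in the first stage of Saegusa oxidations of enones), while the hindered base does not attack the chloromethyl ester at low temperature.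

Step 11
Reactants: 18 chloromethyl (2R)-2-{6-[(tert-butyldimethylsilyl)oxy]-2-[(1S)-1,3,3-trimethylcyclohexyl]cyclohexa-1,5-dien-1-yl}propanoate
Product: 19 (1S,5R)-5-methyl-7-[(1S)-1,3,3-trimethylcyclohexyl]-3-oxabicyclo[4.3.1]dec-6-ene-4,10-dione (the lactone bridging C2 and C6 of the enone ring)
Conditions: AgOTf (1.5 equiv), 2,6-di-tert-butyl-4-methylpyridine (2 equiv), 4 Å molecular sieves, CH2Cl2 (0.005 M), −78 to 0 °C; then aq. NaHCO3
Reagents that add atoms: none
Why: Proposed new method: Ag+ should abstract chloride from the chloromethyl ester to give an acyloxymethyl triflate (an O-acyl oxocarbenium ion), whose CH2 carbon is attacked by C6 of the silyl enol ether, after which the silyloxocarbenium ion loses its silyl group to triflate and leaves the C1 ketone. The closest known reactions are Lewis-acid- or silver-promoted alkylations of silyl enol ethers with α-chloro ethers and α-chloro sulfides and the C-alkylation of enolates with halomethyl esters; an acyloxymethyl cation has not been used in this intramolecular way. The seven-membered lactone closes as a 7-(enolendo)-exo-tet alkylation (seen from the cation, a 7-endo-trig capture of the O=CH2 unit), and the resulting bicyclo[4.3.1]decene is allowed because its bridgehead double bond C2=C3 is trans only within the nine-membered perimeter. The new C6 stereocentre is controlled by Cα: allylic 1,3-strain with the trimethylcyclohexyl group on C3 keeps the Cα–H bond in the diene plane, so the carboxyl arm of the (R)-centre lies over one face only and delivers CH2 to give (S) at C6, whereas the epimeric lactone would need the Cα methyl eclipsed with the C3 substituent. The step needs C- over O-alkylation, secured by the silyl cap on oxygen, and attack by C6 in preference to C2 (a five-membered alternative), which should follow from the much higher nucleophilicity of the silyl enol ether terminus; high dilution suppresses intermolecular alkylation and the hindered pyridine scavenges acid.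

Step 12
Reactants: 19 (1S,5R)-5-methyl-7-[(1S)-1,3,3-trimethylcyclohexyl]-3-oxabicyclo[4.3.1]dec-6-ene-4,10-dione
Product: 20 (2R)-2-{(5S)-5-(hydroxymethyl)-6-oxo-2-[(1S)-1,3,3-trimethylcyclohexyl]cyclohex-1-en-1-yl}propanoic acid
Conditions: Me3SnOH (5 equiv), ClCH2CH2Cl, 70 °C; 0.1 M HCl wash
Reagents that add atoms: trimethyltin hydroxide C[Sn](C)(C)O
Why: Ester hydrolysis with trimethyltin hydroxide proceeds by hydroxide transfer from tin under essentially neutral conditions and is chosen because the liberated β-hydroxy ketone, with its epimerisable C6–H, would not tolerate alkali; strain in the bridged lactone should assist the opening.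

Step 13
Reactants: 20 (2R)-2-{(5S)-5-(hydroxymethyl)-6-oxo-2-[(1S)-1,3,3-trimethylcyclohexyl]cyclohex-1-en-1-yl}propanoic acid
Product: 21 (2R)-2-{(5S)-5-[(formyloxy)methyl]-6-oxo-2-[(1S)-1,3,3-trimethylcyclohexyl]cyclohex-1-en-1-yl}propanoic acid (target)
Conditions: HCO2CH2CF3 (as solvent), 60 °C
Reagents that add atoms: 2,2,2-trifluoroethyl formate O=COCC(F)(F)F
Why: O-Formylation of the primary alcohol by transformylation from an activated formate ester under neutral conditions should give the formate without a base that could trigger β-elimination of formate or epimerisation at C6, and the carboxylic acid is inert to the reagent.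

**Compound list**

1 | 3-methylcyclohex-2-en-1-one | CC1=CC(=O)CCC1 | starting material
2 | phenylboronic acid | OB(O)c1ccccc1 | starting material
3 | (3S)-3-methyl-3-phenylcyclohexan-1-one | c1ccccc1[C@@]2(C)CCCC(=O)C2 | intermediate
4 | [(1S)-1,3,3-trimethylcyclohexyl]benzene | c1ccccc1[C@@]2(C)CCCC(C)(C)C2 | intermediate
5 | (1S)-1,3,3-trimethylcyclohexane-1-carboxylic acid | OC(=O)[C@@]1(C)CCCC(C)(C)C1 | intermediate
6 | 1-[(1S)-1,3,3-trimethylcyclohexyl]ethan-1-one | CC(=O)[C@@]1(C)CCCC(C)(C)C1 | intermediate
7 | trimethyl({1-[(1S)-1,3,3-trimethylcyclohexyl]ethenyl}oxy)silane | C=C(O[Si](C)(C)C)[C@@]1(C)CCCC(C)(C)C1 | intermediate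
8 | methyl (2S)-3-bromo-2-methylpropanoate | C[C@@H](C(=O)OC)CBr | starting material
9 | acryloyl chloride (prop-2-enoyl chloride) | C=CC(=O)Cl | starting material
10 | bromo[(2S)-3-methoxy-2-methyl-3-oxopropyl]zinc | C[C@@H](C(=O)OC)C[Zn]Br | intermediate
11 | methyl (2R)-2-methyl-4-oxohex-5-enoate | C[C@@H](C(=O)OC)CC(=O)C=C | intermediate
12 | methyl (2R)-2-methyl-8-oxo-4-[(trimethylsilyl)oxy]-8-[(1S)-1,3,3-trimethylcyclohexyl]oct-4-enoate (double-bond geometry open) | C[C@@H](C(=O)OC)CC(O[Si](C)(C)C)=CCCC(=O)[C@@]1(C)CCCC(C)(C)C1 | intermediate
13 | methyl (2R)-2-methyl-4,8-dioxo-8-[(1S)-1,3,3-trimethylcyclohexyl]octanoate | C[C@@H](C(=O)OC)CC(=O)CCCC(=O)[C@@]1(C)CCCC(C)(C)C1 | intermediate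
14 | (2R)-2-methyl-4,8-dioxo-8-[(1S)-1,3,3-trimethylcyclohexyl]octanoic acid | C[C@@H](C(=O)O)CC(=O)CCCC(=O)[C@@]1(C)CCCC(C)(C)C1 | intermediate
15 | (2R)-2-{2-hydroxy-6-oxo-2-[(1S)-1,3,3-trimethylcyclohexyl]cyclohexyl}propanoic acid (configuration at the two new ring centres open) | C[C@@H](C(=O)O)C1C(=O)CCCC1(O)[C@@]2(C)CCCC(C)(C)C2 | intermediate
16 | (2R)-2-{6-oxo-2-[(1S)-1,3,3-trimethylcyclohexyl]cyclohex-1-en-1-yl}propanoic acid | C[C@@H](C(=O)O)C1=C([C@@]2(C)CCCC(C)(C)C2)CCCC1=O | intermediate
17 | chloromethyl (2R)-2-{6-oxo-2-[(1S)-1,3,3-trimethylcyclohexyl]cyclohex-1-en-1-yl}propanoate | C[C@@H](C(=O)OCCl)C1=C([C@@]2(C)CCCC(C)(C)C2)CCCC1=O | intermediate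
18 | chloromethyl (2R)-2-{6-[(tert-butyldimethylsilyl)oxy]-2-[(1S)-1,3,3-trimethylcyclohexyl]cyclohexa-1,5-dien-1-yl}propanoate | C[C@@H](C(=O)OCCl)C1=C([C@@]2(C)CCCC(C)(C)C2)CCC=C1O[Si](C)(C)C(C)(C)C | intermediate
19 | (1S,5R)-5-methyl-7-[(1S)-1,3,3-trimethylcyclohexyl]-3-oxabicyclo[4.3.1]dec-6-ene-4,10-dione | C[C@@H](C(=O)OC3)C1=C([C@@]2(C)CCCC(C)(C)C2)CC[C@@H]3C1=O | intermediate
20 | (2R)-2-{(5S)-5-(hydroxymethyl)-6-oxo-2-[(1S)-1,3,3-trimethylcyclohexyl]cyclohex-1-en-1-yl}propanoic acid | C[C@@H](C(=O)O)C1=C([C@@]2(C)CCCC(C)(C)C2)CC[C@@H](CO)C1=O | intermediate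
21 | (2R)-2-{(5S)-5-[(formyloxy)methyl]-6-oxo-2-[(1S)-1,3,3-trimethylcyclohexyl]cyclohex-1-en-1-yl}propanoic acid | C[C@@H](C(=O)O)C1=C([C@@]2(C)CCCC(C)(C)C2)CC[C@@H](COC=O)C1=O | target

**Step count**

Total: 13 steps. Longest linear sequence: 12 steps (steps 1–5 and 7–13); step 6 is a one-step side branch.

**Steps most likely to fail**

Step 11. Ionisation of the chloromethyl ester may be slower than acid-induced loss of the silyl enol ether, and the cation may be captured by the C2=C3 double bond in a five-membered closure or react intermolecularly. The fallback makes the C6–CH2 bond and the lactone in separate, known operations and sets out from acid 16. Double deprotonation with LiN(i-Pr)2 (carboxylate, then the kinetic C6 enolate) and silylation with Me3SiCl would give trimethylsilyl (2R)-2-{6-[(trimethylsilyl)oxy]-2-[(1S)-1,3,3-trimethylcyclohexyl]cyclohexa-1,5-dien-1-yl}propanoate F1. A Mukaiyama aldol reaction of F1 with aqueous formaldehyde under Yb(OTf)3 catalysis, in which the silyl ester is lost to the aqueous medium, would give the C6-hydroxymethyl keto acid F2 as a mixture of epimers at C6. Yamaguchi lactonisation (2,4,6-trichlorobenzoyl chloride, Et3N, then DMAP, toluene, high dilution) would then close the bridge. Only the (6S) epimer can lactonise without forcing the Cα methyl into the plane of the enone, and the amine base is expected to feed the other epimer into the same channel by enolisation at C6. Stereocontrol is then thermodynamic, not kinetic. The route is rejoined at 19.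

Step 8. Addition of the enolate to the tert-alkyl ketone may be sterically retarded, dehydration to the crowded tetrasubstituted alkene may be reluctant, and forcing conditions could erode Cα. The fallback closes the ring without the side chain and attaches the side chain afterwards; it sets out from silyl enol ether 7. Addition of 7 to but-3-en-2-one under the conditions of step 7 would give 1-[(1S)-1,3,3-trimethylcyclohexyl]hexane-1,5-dione F3. Its methyl group should close onto the hindered carbonyl more easily (KOH, MeOH) to give 3-[(1S)-1,3,3-trimethylcyclohexyl]cyclohex-2-en-1-one F4. α-Iodination (I2, pyridine) would give the 2-iodo enone F5. Stille coupling with methyl 2-(tributylstannyl)acrylate (Pd2(dba)3, AsPh3, CuI) would give the dienone ester F6, and saponification (LiOH, THF–H2O) the 2-substituted acrylic acid F7. Asymmetric hydrogenation of F7 with Ru(OAc)2[(R)-BINAP] and H2 would set Cα under catalyst control, the sense being assigned by analogy with 2-arylacrylic acids. The route is rejoined at 16.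

Step 12. Hydroxide transfer to the hindered lactone carbonyl may be slow, and once the bridge is open the β-hydroxy ketone may lose formaldehyde by retro-aldol cleavage, dehydrate, or epimerise at C6. The fallback opens the ring under acid instead of hydrolysing it and sets out from lactone 19. In anhydrous formic acid with a catalytic amount of methanesulfonic acid at 20–40 °C, acid-catalysed acyl exchange (acidolysis) with release of ring strain should give the formyloxy acid directly. Exposure is kept short to limit acid-catalysed enolisation at C6. This bypasses 20, makes no new compound (entry F0 below) and rejoins the route at 21.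

**Further compounds**

F1 | step 11 | trimethylsilyl (2R)-2-{6-[(trimethylsilyl)oxy]-2-[(1S)-1,3,3-trimethylcyclohexyl]cyclohexa-1,5-dien-1-yl}propanoate | C[C@@H](C(=O)O[Si](C)(C)C)C1=C([C@@]2(C)CCCC(C)(C)C2)CCC=C1O[Si](C)(C)C
F2 | step 11 | (2R)-2-{5-(hydroxymethyl)-6-oxo-2-[(1S)-1,3,3-trimethylcyclohexyl]cyclohex-1-en-1-yl}propanoic acid, both epimers at the hydroxymethyl-bearing carbon | C[C@@H](C(=O)O)C1=C([C@@]2(C)CCCC(C)(C)C2)CCC(CO)C1=O
F3 | step 8 | 1-[(1S)-1,3,3-trimethylcyclohexyl]hexane-1,5-dione | CC(=O)CCCC(=O)[C@@]1(C)CCCC(C)(C)C1
F4 | step 8 | 3-[(1S)-1,3,3-trimethylcyclohexyl]cyclohex-2-en-1-one | O=C1C=C(CCC1)[C@@]2(C)CCCC(C)(C)C2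
F5 | step 8 | 2-iodo-3-[(1S)-1,3,3-trimethylcyclohexyl]cyclohex-2-en-1-one | O=C1C(I)=C(CCC1)[C@@]2(C)CCCC(C)(C)C2
F6 | step 8 | methyl 2-{6-oxo-2-[(1S)-1,3,3-trimethylcyclohexyl]cyclohex-1-en-1-yl}prop-2-enoate | C=C(C(=O)OC)C1=C([C@@]2(C)CCCC(C)(C)C2)CCCC1=O
F7 | step 8 | 2-{6-oxo-2-[(1S)-1,3,3-trimethylcyclohexyl]cyclohex-1-en-1-yl}prop-2-enoic acid | C=C(C(=O)O)C1=C([C@@]2(C)CCCC(C)(C)C2)CCCC1=O
F0 | step 12 | none | none
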